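**Retrosynthetic overview**

1. Rings are lettered A (4-hydroxy-2-methoxybenzyl arene), B (3-hydroxy-2,4-dimethoxyphenyl), C (catechol), D (cyclohexenone), E (tetrahydrofuran), F (dihydropyran) and G (the carbocycle that fuses C to D). Ring G is opened first: intramolecular Friedel–Crafts hydroxyalkylation of ring C on the α-diketone of ring D, run together with removal of all methoxymethyl groups.
2. Key disconnection: ring E of the 8-oxabicyclo[3.2.1]octadiene is cut at the bond from the bridging ether oxygen to the quaternary ring-D carbon and at the C–C bond between the benzyl-bearing methine and the ring-C-bearing methine. Forward, a photoredox decarboxylative radical-polar crossover (3+2) annulation of a β-hydroxy redox-active ester across the exocyclic C=C of a ring-D para-quinone methide closes the seven-membered carbocycle and rings E and F, and dearomatises ring D.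
3. Enabling feature: in ring D the ketone carbon is para to the quaternary ether carbon, and that carbon carries the benzylic methine of ring C. Ring D can therefore enter as a para-hydroxybenzhydryl phenol, which gives first a quinone methide (radical acceptor at the methine carbon) and then a phenoxonium ion (oxygen acceptor at the para carbon).
4. The cyclisation substrate comes from an Evans aldol (the single controlling stereocentre) of a ring-A propanoyl imide with a (Z)-2,3-diarylpropenal. The enal comes from a three-component carbomagnesiation/cross-coupling of propargyl alcohol, a ring-B Grignard reagent and the ring-D aryl bromide, itself made by adding a ring-C aryllithium to a bromobenzaldehyde.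
5. Order of ring formation: A–D arrive as arenes; the seven-membered carbocycle, then E and F, form in step 15; G forms in step 16.

Key step: step 15

Remark on the chemistry: the benzhydryl ether carbon between rings C and D is formed without control in step 4 and is left undefined in the SMILES of 7, 8, 15, 16 and 26–29 (epimer mixtures); it becomes trigonal in step 15, so this has no consequence. MOM = methoxymethyl, TBS = tert-butyldimethylsilyl.

**Route**

Step 1
Reactants: 1 2-bromo-4,5-dihydroxybenzaldehyde
Product: 2 2-bromo-4-hydroxy-5-(methoxymethoxy)benzaldehyde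
Conditions: NaH (2.2 equiv), DMSO, 20 °C; MOMCl (1.0 equiv), 0→20 °C
Reagents that add atoms: chloromethyl methyl ether, COCCl
Why: In the dianion the 5-oxide, which is not conjugated with the aldehyde, is the more nucleophilic oxygen, so one equivalent of the chloride should give a regioselective Williamson etherification at O-5.

Step 2
Reactants: 2 2-bromo-4-hydroxy-5-(methoxymethoxy)benzaldehyde
Product: 3 2-bromo-4-[(tert-butyldimethylsilyl)oxy]-5-(methoxymethoxy)benzaldehyde
Conditions: TBSCl, imidazole, DMF, 0→20 °C
Reagents that add atoms: tert-butyldimethylsilyl chloride, CC(C)(C)[Si](C)(C)Cl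
Why: Imidazole-mediated silylation of the remaining para hydroxyl gives an aryl silyl ether that can later be removed by base without touching the acetal ethers.

Step 3
Reactants: 4 4-bromobenzene-1,2-diol
Product: 5 4-bromo-1,2-bis(methoxymethoxy)benzene
Conditions: MOMCl, i-Pr2NEt, CH2Cl2, 0→20 °C
Reagents that add atoms: chloromethyl methyl ether, COCCl
Why: Williamson-type O-alkylation of both phenols gives the base-stable, acid-labile bis-acetal needed for the organolithium step.

Step 4
Reactants: 5 4-bromo-1,2-bis(methoxymethoxy)benzene; 3 2-bromo-4-[(tert-butyldimethylsilyl)oxy]-5-(methoxymethoxy)benzaldehyde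
Product: 8 1-bromo-2-{[3,4-bis(methoxymethoxy)phenyl](methoxy)methyl}-4-(methoxymethoxy)-5-[(tert-butyldimethylsilyl)oxy]benzene, via aryllithium 6 (not isolated), via lithium alkoxide 7 (not isolated)
Conditions: 5, n-BuLi, THF, −78 °C; 3, −78 °C; MeI, DMPU, −78→20 °C
Reagents that add atoms: iodomethane, CI
Why: Bromine–lithium exchange, 1,2-addition of the aryllithium to the aldehyde (faster than exchange with the second aryl bromide) and in-situ Williamson methylation of the alkoxide give the benzhydryl methyl ether, whose new centre is formed without control and is erased in step 15.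

Step 5
Reactants: 9 2,6-dimethoxyphenol
Product: 10 1,3-dimethoxy-2-(methoxymethoxy)benzene
Conditions: NaH, THF, 0 °C; MOMCl, 0→20 °C
Reagents that add atoms: chloromethyl methyl ether, COCCl
Why: Williamson etherification of the hindered phenoxide protects the ring-B hydroxyl and leaves the two methoxy groups as ortho-directing groups.

Step 6
Reactants: 10 1,3-dimethoxy-2-(methoxymethoxy)benzene; 11 prop-2-yn-1-ol; 8 1-bromo-2-{[3,4-bis(methoxymethoxy)phenyl](methoxy)methyl}-4-(methoxymethoxy)-5-[(tert-butyldimethylsilyl)oxy]benzene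
Product: 15 (Z)-2-[2,4-dimethoxy-3-(methoxymethoxy)phenyl]-3-[2-{[3,4-bis(methoxymethoxy)phenyl](methoxy)methyl}-4-(methoxymethoxy)-5-(TBS-oxy)phenyl]prop-2-en-1-ol, via aryllithium 12 (not isolated), via aryl Grignard reagent 13 (not isolated), via alkenylmagnesium alkoxide 14 (not isolated)
Conditions: 10, n-BuLi, THF, 0→20 °C; MgBr2·OEt2, 0 °C; 11 (premixed with i-PrMgCl), CuI (10 mol %), THF/toluene, 0→60 °C; then 8, Pd(PPh3)4 (5 mol %), 60 °C
Reagents that add atoms: none
Why: Directed ortho-lithiation next to a methoxy group and transmetalation give the aryl Grignard reagent, whose copper-catalysed, alkoxide-directed anti-carbomagnesiation of propargyl alcohol puts the aryl group on the internal carbon and magnesium cis to the CH2O group, and a palladium-catalysed Kumada-type cross-coupling with retention then places ring D cis to the hydroxymethyl group.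

Step 7
Reactants: 15 the (Z)-allylic alcohol of step 6
Product: 16 (Z)-2-[2,4-dimethoxy-3-(methoxymethoxy)phenyl]-3-[2-{[3,4-bis(methoxymethoxy)phenyl](methoxy)methyl}-4-(methoxymethoxy)-5-(TBS-oxy)phenyl]prop-2-enal
Conditions: MnO2, CH2Cl2, 20 °C
Reagents that add atoms: none
Why: Neutral MnO2 oxidation of the primary allylic alcohol gives the enal without isomerising the trisubstituted alkene or touching the ethers.

Step 8
Reactants: 17 4-hydroxy-2-methoxybenzaldehyde
Product: 18 2-methoxy-4-(methoxymethoxy)benzaldehyde
Conditions: MOMCl, i-Pr2NEt, CH2Cl2, 0→20 °C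
Reagents that add atoms: chloromethyl methyl ether, COCCl
Why: Williamson-type protection of the ring-A phenol as the acetal ether.

Step 9
Reactants: 18 2-methoxy-4-(methoxymethoxy)benzaldehyde; 19 malonic acid
Product: 20 (E)-3-[2-methoxy-4-(methoxymethoxy)phenyl]prop-2-enoic acid
Conditions: pyridine, piperidine (cat.), 90 °C
Reagents that add atoms: none
Why: Knoevenagel–Doebner condensation with decarboxylation gives the (E)-cinnamic acid under basic conditions that the acetal tolerates.

Step 10
Reactants: 20 (E)-3-[2-methoxy-4-(methoxymethoxy)phenyl]prop-2-enoic acid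
Product: 21 3-[2-methoxy-4-(methoxymethoxy)phenyl]propanoic acid
Conditions: H2 (1 atm), Pd/C, EtOAc, 20 °C
Reagents that add atoms: none
Why: Heterogeneous catalytic hydrogenation saturates only the conjugated C=C bond.

Step 11
Reactants: 21 3-[2-methoxy-4-(methoxymethoxy)phenyl]propanoic acid; 22 (S)-4-benzyl-1,3-oxazolidin-2-one
Product: 24 (S)-4-benzyl-3-{3-[2-methoxy-4-(methoxymethoxy)phenyl]propanoyl}-1,3-oxazolidin-2-one, via mixed anhydride 23 (not isolated)
Conditions: PivCl, Et3N, THF, −20 °C; then 22, LiCl, −20→20 °C
Reagents that add atoms: none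
Why: N-Acylation of the oxazolidinone through the mixed pivalic anhydride, with attack at the less hindered carbonyl, installs the chiral auxiliary.

Step 12
Reactants: 24 the imide of step 11; 16 the (Z)-enal of step 7
Product: 26 (S)-4-benzyl-3-[(2S,3S,4Z)-3-hydroxy-2-[2-methoxy-4-(methoxymethoxy)benzyl]-4-[2,4-dimethoxy-3-(methoxymethoxy)phenyl]-5-{2-[(3,4-bis(methoxymethoxy)phenyl)(methoxy)methyl]-4-(methoxymethoxy)-5-(TBS-oxy)phenyl}pent-4-enoyl]-1,3-oxazolidin-2-one, via boron enolate 25 (not isolated)
Conditions: Bu2BOTf, i-Pr2NEt, CH2Cl2, −78→0 °C; 16, −78→0 °C; pH 7 buffer, MeOH, H2O2, 0 °C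
Reagents that add atoms: none
Why: Evans syn-aldol reaction in which the (Z)-boron enolate reacts through a closed chair transition state with one face shielded by the (S)-benzyl auxiliary, which should set the (2S,3S) configuration; the 3-carbinol is the one stereocentre carried into the target.

Step 13
Reactants: 26 the aldol adduct of step 12
Product: 28 (2S,3S,4Z)-3-hydroxy-2-[2-methoxy-4-(methoxymethoxy)benzyl]-4-[2,4-dimethoxy-3-(methoxymethoxy)phenyl]-5-{2-[(3,4-bis(methoxymethoxy)phenyl)(methoxy)methyl]-5-hydroxy-4-(methoxymethoxy)phenyl}pent-4-enoic acid, via peroxy acid 27 (not isolated)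
Conditions: LiOH·H2O, H2O2, THF/H2O, 0→20 °C; Na2SO3; HCl (1 M) to pH 4, 0 °C
Reagents that add atoms: hydrogen peroxide, OO
Why: Hydroperoxide cleavage of the imide at the exocyclic carbonyl followed by hydroxide cleavage of the base-labile aryl silyl ether frees the acid and the ring-D phenol without touching the two stereocentres.

Step 14
Reactants: 28 the phenol acid of step 13
Product: 29 4,5,6,7-tetrachloro-1,3-dioxoisoindolin-2-yl (2S,3S,4Z)-3-hydroxy-2-[2-methoxy-4-(methoxymethoxy)benzyl]-4-[2,4-dimethoxy-3-(methoxymethoxy)phenyl]-5-{2-[(3,4-bis(methoxymethoxy)phenyl)(methoxy)methyl]-5-hydroxy-4-(methoxymethoxy)phenyl}pent-4-enoate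
Conditions: N-hydroxytetrachlorophthalimide, DIC, CH2Cl2, 0→20 °C
Reagents that add atoms: N-hydroxytetrachlorophthalimide, ON1C(=O)c2c(Cl)c(Cl)c(Cl)c(Cl)c2C1=O
Why: Carbodiimide (Steglich-type) esterification without an acyl-transfer catalyst should acylate the acidic N-hydroxyimide in preference to the hindered secondary alcohol and the phenol, giving the redox-active ester.

Step 15
Reactants: 29 the redox-active ester of step 14
Product: 31 penta-MOM oxa-bridged dienone (ring D is a 2-(methoxymethoxy)cyclohexa-2,5-dien-1-one whose C-4 is the ether bridgehead; rings E and F closed; ring-A benzyl group exo and ring-C aryl group endo on the 8-oxabicyclo[3.2.1]octadiene), via quinone methide 30 (not isolated)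
Conditions: (PhO)2P(O)OH (20 mol %), 5 Å MS, CH2Cl2/MeCN, 20 °C, dark; then 4CzIPN (2 mol %), 456 nm LEDs, 20 °C
Reagents that add atoms: none
Why: Proposed new method: diphenyl phosphate expels methanol from the para-hydroxybenzhydryl ether to give ring-D para-quinone methide 30; photoexcited 4CzIPN then reduces the tetrachlorophthalimide ester, CO2 is lost and the secondary alkyl radical adds to the methide carbon in a 7-endo-trig closure driven by re-aromatisation, after which the 4CzIPN radical cation oxidises the phenoxyl radical to a phenoxonium ion that the neighbouring secondary hydroxyl traps at the para carbon, one transannular ipso attack that closes the tetrahydrofuran (five-membered mode) and the dihydropyran (six-membered mode) and leaves ring D as the 4,4-disubstituted dienone. The closest known reaction types are the redox-neutral radical-polar crossover carbo-etherification of styrenes with redox-active esters, decarboxylative radical 1,6-additions to para-quinone methides and the oxidative dearomatising etherification of para-alkylphenols; new is their union on one exocyclic C=C bond. The benzyl-bearing and the aryl-bearing methine centres are set in the radical closure by the (S)-carbinol: allylic 1,2-strain against ring B holds its C–O bond pseudo-axial in a chair-like seven-membered transition state in which the benzyl group and ring C sit trans-diequatorial, so the benzyl group should end cis and ring C trans to the oxygen. The quaternary ether centre then follows because the pseudo-axial oxygen can reach only one face of the planar phenoxonium ring. The step needs radical attack at the methide carbon and not at the ring enone carbons, which re-aromatisation secures, and etherification faster than loss of the benzylic proton, which the five-membered intramolecular closure and the acetal cap on the second ring-D oxygen (no ortho-quinone tautomer) secure.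

Step 16
Reactants: 31 the oxa-bridged dienone of step 15
Product: 33 CNP0246028.1, via deprotected diketone 32 (not isolated)
Conditions: HCl (2 M in MeOH), THF, 0→40 °C
Reagents that add atoms: none
Why: Acid-catalysed acetal exchange with methanol removes the five methoxymethyl groups, the freed enol tautomerises to the α-diketone, and an intramolecular Friedel–Crafts hydroxyalkylation by the ring-C carbon para to a hydroxyl closes ring G; the tertiary carbinol can form only in the cis-bridged (bicyclo[3.3.1]) sense.

**Compound list**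

1 | 2-bromo-4,5-dihydroxybenzaldehyde | O=Cc1cc(O)c(O)cc1Br | starting material
2 | 2-bromo-4-hydroxy-5-(methoxymethoxy)benzaldehyde | O=Cc1cc(OCOC)c(O)cc1Br | intermediate
3 | 2-bromo-4-[(tert-butyldimethylsilyl)oxy]-5-(methoxymethoxy)benzaldehyde | O=Cc1cc(OCOC)c(O[Si](C)(C)C(C)(C)C)cc1Br | intermediate
4 | 4-bromobenzene-1,2-diol | Oc1ccc(Br)cc1O | starting material
5 | 4-bromo-1,2-bis(methoxymethoxy)benzene | COCOc1ccc(Br)cc1OCOC | intermediate
6 | [3,4-bis(methoxymethoxy)phenyl]lithium | COCOc1ccc([Li])cc1OCOC | intermediate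
7 | lithium alkoxide of [3,4-bis(methoxymethoxy)phenyl]{2-bromo-5-(methoxymethoxy)-4-(TBS-oxy)phenyl}methanol (racemic) | [Li]OC(c1ccc(OCOC)c(OCOC)c1)c1cc(OCOC)c(O[Si](C)(C)C(C)(C)C)cc1Br | intermediate
8 | 1-bromo-2-{[3,4-bis(methoxymethoxy)phenyl](methoxy)methyl}-4-(methoxymethoxy)-5-[(tert-butyldimethylsilyl)oxy]benzene (racemic) | COC(c1ccc(OCOC)c(OCOC)c1)c1cc(OCOC)c(O[Si](C)(C)C(C)(C)C)cc1Br | intermediate
9 | 2,6-dimethoxyphenol | COc1cccc(OC)c1O | starting material
10 | 1,3-dimethoxy-2-(methoxymethoxy)benzene | COCOc1c(OC)cccc1OC | intermediate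
11 | prop-2-yn-1-ol | C#CCO | starting material
12 | [2,4-dimethoxy-3-(methoxymethoxy)phenyl]lithium | COCOc1c(OC)ccc([Li])c1OC | intermediate
13 | [2,4-dimethoxy-3-(methoxymethoxy)phenyl]magnesium bromide | COCOc1c(OC)ccc([Mg]Br)c1OC | intermediate
14 | 4-[2,4-dimethoxy-3-(methoxymethoxy)phenyl]-2,5-dihydro-1,2-oxamagnesole (cyclic (Z)-alkenylmagnesium alkoxide) | COCOc1c(OC)ccc(C2=C[Mg]OC2)c1OC | intermediate
15 | (Z)-2-[2,4-dimethoxy-3-(methoxymethoxy)phenyl]-3-[2-{[3,4-bis(methoxymethoxy)phenyl](methoxy)methyl}-4-(methoxymethoxy)-5-(TBS-oxy)phenyl]prop-2-en-1-ol | OC/C(c1ccc(OC)c(OCOC)c1OC)=C\c1cc(O[Si](C)(C)C(C)(C)C)c(OCOC)cc1C(OC)c1ccc(OCOC)c(OCOC)c1 | intermediate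
16 | (Z)-2-[2,4-dimethoxy-3-(methoxymethoxy)phenyl]-3-[2-{[3,4-bis(methoxymethoxy)phenyl](methoxy)methyl}-4-(methoxymethoxy)-5-(TBS-oxy)phenyl]prop-2-enal | O=C/C(c1ccc(OC)c(OCOC)c1OC)=C\c1cc(O[Si](C)(C)C(C)(C)C)c(OCOC)cc1C(OC)c1ccc(OCOC)c(OCOC)c1 | intermediate
17 | 4-hydroxy-2-methoxybenzaldehyde | COc1cc(O)ccc1C=O | starting material
18 | 2-methoxy-4-(methoxymethoxy)benzaldehyde | COCOc1ccc(C=O)c(OC)c1 | intermediate
19 | malonic acid | OC(=O)CC(=O)O | starting material
20 | (E)-3-[2-methoxy-4-(methoxymethoxy)phenyl]prop-2-enoic acid | COCOc1ccc(/C=C/C(=O)O)c(OC)c1 | intermediate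
21 | 3-[2-methoxy-4-(methoxymethoxy)phenyl]propanoic acid | COCOc1ccc(CCC(=O)O)c(OC)c1 | intermediate
22 | (S)-4-benzyl-1,3-oxazolidin-2-one | O=C1N[C@@H](Cc2ccccc2)CO1 | starting material
23 | 3-[2-methoxy-4-(methoxymethoxy)phenyl]propanoic pivalic anhydride | COCOc1ccc(CCC(=O)OC(=O)C(C)(C)C)c(OC)c1 | intermediate
24 | (S)-4-benzyl-3-{3-[2-methoxy-4-(methoxymethoxy)phenyl]propanoyl}-1,3-oxazolidin-2-one | COCOc1ccc(CCC(=O)N2[C@@H](Cc3ccccc3)COC2=O)c(OC)c1 | intermediate
25 | (Z)-dibutylboron enolate of 24 | CCCCB(CCCC)O/C(=C\Cc1ccc(OCOC)cc1OC)N1[C@@H](Cc2ccccc2)COC1=O | intermediate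
26 | (S)-4-benzyl-3-[(2S,3S,4Z)-aldol adduct]oxazolidinone (full name in step 12) | COCOc1ccc(C[C@H](C(=O)N2[C@@H](Cc3ccccc3)COC2=O)[C@H](O)/C(c2ccc(OC)c(OCOC)c2OC)=C\c2cc(O[Si](C)(C)C(C)(C)C)c(OCOC)cc2C(OC)c2ccc(OCOC)c(OCOC)c2)c(OC)c1 | intermediate
27 | (2S,3S,4Z)-peroxy acid from 26 (aryl silyl ether still in place) | COCOc1ccc(C[C@H](C(=O)OO)[C@H](O)/C(c2ccc(OC)c(OCOC)c2OC)=C\c2cc(O[Si](C)(C)C(C)(C)C)c(OCOC)cc2C(OC)c2ccc(OCOC)c(OCOC)c2)c(OC)c1 | intermediate
28 | (2S,3S,4Z)-β-hydroxy acid with free ring-D phenol (full name in step 13) | COCOc1ccc(C[C@H](C(=O)O)[C@H](O)/C(c2ccc(OC)c(OCOC)c2OC)=C\c2cc(O)c(OCOC)cc2C(OC)c2ccc(OCOC)c(OCOC)c2)c(OC)c1 | intermediate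
29 | tetrachlorophthalimide (redox-active) ester of 28 | COCOc1ccc(C[C@H](C(=O)ON2C(=O)c3c(Cl)c(Cl)c(Cl)c(Cl)c3C2=O)[C@H](O)/C(c2ccc(OC)c(OCOC)c2OC)=C\c2cc(O)c(OCOC)cc2C(OC)c2ccc(OCOC)c(OCOC)c2)c(OC)c1 | intermediate
30 | ring-D para-quinone methide of 29 (4-[3,4-bis(methoxymethoxy)benzylidene]-2-(methoxymethoxy)cyclohexa-2,5-dien-1-one carrying the pentenoate chain at C-5; methide geometry not defined) | COCOc1ccc(C[C@H](C(=O)ON2C(=O)c3c(Cl)c(Cl)c(Cl)c(Cl)c3C2=O)[C@H](O)/C(c2ccc(OC)c(OCOC)c2OC)=C\C2=CC(=O)C(OCOC)=CC2=Cc2ccc(OCOC)c(OCOC)c2)c(OC)c1 | intermediate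
31 | penta-MOM oxa-bridged dienone (description in step 15; carbinol-derived methine S, benzyl exo, ring-C aryl endo) | COc1cc(OCOC)ccc1C[C@@H]1[C@@H]2O[C@@]3([C@H]1c1ccc(OCOC)c(OCOC)c1)C=C(OCOC)C(=O)C=C3C=C2c2ccc(OC)c(OCOC)c2OC | intermediate
32 | deprotected α-diketone (all five acetals removed, ring G still open) | COc1cc(O)ccc1C[C@@H]1[C@@H]2O[C@@]3([C@H]1c1ccc(O)c(O)c1)CC(=O)C(=O)C=C3C=C2c2ccc(OC)c(O)c2OC | intermediate
33 | CNP0246028.1 | COc1cc(O)ccc1C[C@@H]1[C@@H]2O[C@@]34C[C@@](O)(C(=O)C=C3C=C2c2ccc(OC)c(O)c2OC)c2cc(O)c(O)cc2[C@@H]14 | target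

**Step count and risks**

Total step count: 16. Longest linear sequence: 10 steps (1 → 2 → 3 → 8 → 15 → 16 → 26 → 28 → 29 → 31 → 33).

Steps most likely to fail:

1. Step 15 (carries the label "Proposed new method:"). The quinone methide may be captured by the neighbouring hydroxyl or oligomerise before the radical is formed. The phenoxonium ion may lose its benzylic proton instead of being etherified. The seven-membered radical closure may give the wrong configuration at the benzyl-bearing centre. Fallback with known reaction types, setting out from 29 and coming back at 31: a reductive decarboxylative Giese-type 1,6-addition to the quinone methide (Hantzsch ester, 4CzIPN, (PhO)2P(O)OH, 456 nm LEDs) should close only the seven-membered ring and give bicyclic phenol F1. Treatment of bicyclic phenol F1 with PhI(OAc)2 in (CF3)2CHOH/CH2Cl2 at 0 °C, the standard oxidative dearomatising etherification of a para-substituted phenol by a tethered alcohol, should then form the ether bridge and give 31.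

2. Step 6. The carbomagnesiation may stall, the alkenylmagnesium intermediate may be protonated before coupling, the aryl Grignard reagent may couple directly with the bromide, or the alkene geometry may erode at 60 °C. Fallback, setting out from 10, 11 and 8 and coming back at 15: the carbomagnesiation is run alone and quenched with I2 to give vinyl iodide F2. Bromide 8 is converted by Miyaura borylation (B2pin2, Pd(dppf)Cl2, KOAc) into boronic ester F3. Suzuki–Miyaura coupling of vinyl iodide F2 with boronic ester F3 (Pd(PPh3)4, K3PO4) should give 15 with retention of geometry.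

3. Step 16. Released formaldehyde equivalents may alkylate the freed electron-rich rings, methanol may add to the dienone, and ring closure may be slow because the diketone rests as its enol. Fallback, setting out from 31 and coming back at 33: only the enol acetal is cleaved (PPTS, MeOH, 20 °C) to give α-diketone F4. A Lewis-acid Friedel–Crafts hydroxyalkylation (Sc(OTf)3, CH2Cl2) closes ring G on the still-protected ring C to give bridged carbinol F5. The four aryl acetals of bridged carbinol F5 are then removed (HCl, MeOH) to give 33.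

**Further compounds**

F1 | step 15 | bicyclic phenol: 7-hydroxy-6,7-dihydro-5H-benzo[7]annulene with ring C at C-5, the ring-A benzyl group at C-6, ring B at C-8 and a free phenol para to C-5 | COc1cc(OCOC)ccc1C[C@@H]1[C@H](O)C(c2ccc(OC)c(OCOC)c2OC)=Cc2cc(O)c(OCOC)cc2[C@H]1c1ccc(OCOC)c(OCOC)c1
F2 | step 6 | (Z)-2-[2,4-dimethoxy-3-(methoxymethoxy)phenyl]-3-iodoprop-2-en-1-ol | OC/C(c1ccc(OC)c(OCOC)c1OC)=C\I
F3 | step 6 | pinacol boronic ester of 8 (boron in place of bromine) | COC(c1ccc(OCOC)c(OCOC)c1)c1cc(OCOC)c(O[Si](C)(C)C(C)(C)C)cc1B1OC(C)(C)C(C)(C)O1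
F4 | step 16 | α-diketone with the four aryl acetals still in place | COc1cc(OCOC)ccc1C[C@@H]1[C@@H]2O[C@@]3([C@H]1c1ccc(OCOC)c(OCOC)c1)CC(=O)C(=O)C=C3C=C2c2ccc(OC)c(OCOC)c2OC
F5 | step 16 | tetra-MOM ether of the target (ring G closed) | COc1cc(OCOC)ccc1C[C@@H]1[C@@H]2O[C@@]34C[C@@](O)(C(=O)C=C3C=C2c2ccc(OC)c(OCOC)c2OC)c2cc(OCOC)c(OCOC)cc2[C@@H]14
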